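**Strategy.** The route rests on making ring B of the cis-decalin (C4a, C5, C6, C7, C8, C8a; target locants) from a cyclopentane. A cis-hydrindane cyclopentanol, whose carbinol carbon (future C6) carries a 3-arylprop-1-en-2-yl group, undergoes a hydrogen-atom-transfer-initiated semipinacol shift of C4a from C6 to the alkene carbon. This single operation expands the ring to the C6 cyclohexanone, forges the C4a–C5 bond and sets the C5 quaternary centre bearing methyl and arylmethyl; it exploits that C5 lies between C4a–H and a C6 carbon that can be a ketone before it becomes CH–CH3. The precursor comes from an asymmetric conjugate addition/annulation on 3-methylcyclopentenone; ring A is completed afterwards.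

Key step: step 9

Remark: bicyclic compounds from 15 on carry the decalin locants of the target (C1 bears the acid chain, C2 the isopropylidene, C4a the ring-fusion hydrogen, C5 methyl and arylmethyl, C6 the secondary methyl, C8a the angular methyl); Ar = 5-methoxy-3-methyl-2-[tri(propan-2-yl)silyloxy]phenyl; Co(salen) is the complex of divalent cobalt with the dianion of N,N'-bis(3,5-di-tert-butylsalicylidene)cyclohexane-1,2-diamine; the carbinol centre made in step 8 is carried as an epimer mixture because step 9 removes it.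

Step 1
Reactants: 1 4-methoxy-2-methylphenol; 2 2,3-dibromoprop-1-ene
Product: 3 1-[(2-bromoprop-2-en-1-yl)oxy]-4-methoxy-2-methylbenzene
Conditions: K2CO3, acetone, reflux
Reagents that add atoms: none
Why: Williamson ether synthesis, in which the phenoxide should displace only the allylic bromide while the vinylic bromide stays untouched.

Step 2
Reactants: 3 1-[(2-bromoprop-2-en-1-yl)oxy]-4-methoxy-2-methylbenzene
Product: 4 2-(2-bromoprop-2-en-1-yl)-4-methoxy-6-methylphenol
Conditions: PhNEt2, 190 °C
Reagents that add atoms: none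
Why: Aromatic Claisen rearrangement, which should deliver the 2-bromoallyl group to the only free ortho position and so fix the 1,2,3,5-substitution pattern of the arene.

Step 3
Reactants: 4 2-(2-bromoprop-2-en-1-yl)-4-methoxy-6-methylphenol
Product: 5 [2-(2-bromoprop-2-en-1-yl)-4-methoxy-6-methylphenoxy]tri(propan-2-yl)silane
Conditions: i-Pr3SiOTf, 2,6-lutidine, CH2Cl2, 0 °C to 25 °C
Reagents that add atoms: triisopropylsilyl trifluoromethanesulfonate, CC(C)[Si](OS(=O)(=O)C(F)(F)F)(C(C)C)C(C)C
Why: Silylation of the hindered phenol with a silyl triflate; the bulky silyl ether should survive organolithium and acid, lower the nucleophilicity of the phenol oxygen for step 9, and fall off in the last step.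

Step 4
Reactants: 6 5-chloropent-1-yne; 7 3-methylcyclopent-2-en-1-one
Product: 9 (3R)-3-(5-chloropent-1-en-2-yl)-3-methylcyclopentan-1-one, via alkenylalane 8 (not isolated)
Conditions: i-Bu2AlH, Ni(dppp)Cl2 (3 mol%), THF, 22 °C; then 7, CuCl2·2H2O (5 mol%), chiral sulfonate-bearing imidazolinium salt (carbene precursor, 5 mol%), THF, −30 °C
Reagents that add atoms: none
Why: Nickel-catalysed Markovnikov hydroalumination should give the 1,1-disubstituted alkenylalane, and the copper–carbene-catalysed enantioselective conjugate addition to the β-methyl enone should set the quaternary carbon (future C8a) under catalyst control, the ligand enantiomer being chosen for the (R)-ketone.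

Step 5
Reactants: 9 (3R)-3-(5-chloropent-1-en-2-yl)-3-methylcyclopentan-1-one
Product: 10 (3aR,7aR)-3a-methyl-4-methylideneoctahydro-1H-inden-1-one
Conditions: t-BuOK, t-BuOH/THF, 25 °C
Reagents that add atoms: none
Why: Intramolecular enolate alkylation (methylenecyclohexane annulation); of the equilibrating enolates only the one next to the quaternary carbon can reach the chloride (6-exo-tet), and the tether should enforce the cis ring fusion (future C4a–H cis to the angular methyl).

Step 6
Reactants: 10 (3aR,7aR)-3a-methyl-4-methylideneoctahydro-1H-inden-1-one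
Product: 11 (3aR,7aR)-3a-methylhexahydro-1H-indene-1,4(2H)-dione
Conditions: O3, CH2Cl2/MeOH, −78 °C; then Me2S
Reagents that add atoms: ozone, [O-][O+]=O
Why: Ozonolysis with reductive work-up should turn the exocyclic methylene into the six-ring ketone (future C1) that later activates C2.

Step 7
Reactants: 5 [2-(2-bromoprop-2-en-1-yl)-4-methoxy-6-methylphenoxy]tri(propan-2-yl)silane; 11 (3aR,7aR)-3a-methylhexahydro-1H-indene-1,4(2H)-dione
Product: 13 (1S,3aR,7aR)-1-(3-Ar-prop-1-en-2-yl)-1-hydroxy-3a-methyloctahydro-4H-inden-4-one, via alkenyllithium 12 (not isolated)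
Conditions: 5, t-BuLi (2 equiv), Et2O, −78 °C; CeCl3, THF, −78 °C; then 11
Reagents that add atoms: none
Why: Bromine–lithium exchange and organocerium 1,2-addition; the cyclopentanone should react before the cyclohexanone that is flanked by the quaternary carbon, and attack on the convex face (anti to the adjacent ring-B bond) should place the alkenyl group cis to the ring-fusion hydrogen and the angular methyl.

Step 8
Reactants: 13 (1S,3aR,7aR)-1-(3-Ar-prop-1-en-2-yl)-1-hydroxy-3a-methyloctahydro-4H-inden-4-one
Product: 14 (1S,3aR,7aR)-1-(3-Ar-prop-1-en-2-yl)-1-hydroxy-5-(2-hydroxypropan-2-yl)-3a-methyloctahydro-4H-inden-4-one (C5 epimers)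
Conditions: LiN(i-Pr)2 (2.2 equiv), THF, −78 °C; acetone; AcOH quench
Reagents that add atoms: acetone, CC(C)=O
Why: Aldol addition; the ketone can enolise only toward its CH2 (the other α-carbon is quaternary), so the isopropylidene carbons should enter regiospecifically at the future C2.

Step 9
Reactants: 14 (1S,3aR,7aR)-1-(3-Ar-prop-1-en-2-yl)-1-hydroxy-5-(2-hydroxypropan-2-yl)-3a-methyloctahydro-4H-inden-4-one
Product: 16 (4aS,5R,8aR)-5-(Ar-methyl)-5,8a-dimethyl-2-(propan-2-ylidene)octahydronaphthalene-1,6-dione, via hydroxy diketone 15 (not isolated)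
Conditions: Co(salen) (5 mol%), N-fluoro-2,4,6-trimethylpyridinium triflate, PhSiH3, acetone, 0 °C to 25 °C; then TsOH·H2O (20 mol%), toluene, 50 °C
Reagents that add atoms: none
Why: A cobalt hydride formed from Co(salen), the N-fluoropyridinium oxidant and PhSiH3 should transfer a hydrogen atom to the terminal CH2 of the only alkene; the tertiary radical at the future C5 is oxidised to a cation equivalent (an alkylcobalt of tetravalent cobalt), and the ring bond C6–C4a shifts to C5 while the carbinol becomes the C6 ketone. The closest known reactions are the hydrogen-atom-transfer-initiated radical–polar crossover semipinacol rearrangements of tertiary allylic alcohols and the electrophile-induced ring expansions of 1-alkenylcyclopentanols (D-homoannulation of 17-vinyl steroids). Ring B is not closed by a cyclisation but arises from the cyclopentane by a one-carbon ring expansion (1,2-alkyl shift), with C4a migrating with retention so that the cis ring fusion is kept. The new quaternary centre C5 is under substrate control: the cationic carbon sits on the convex face, and the shift should pass through the rotamer that keeps the large arylmethyl group outside and the methyl group over the ring, which places the methyl cis to C4a–H and to the C8a methyl. The step needs migration of the tertiary C4a and not of the C7 methylene, which the higher migratory aptitude of the more substituted carbon should secure, and it needs the cation to be taken by the shift and not by an oxygen, for which the bulky silyl ether on the phenol was chosen. The TsOH added afterwards should dehydrate the tertiary aldol to the conjugated isopropylidene ketone.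

Step 10
Reactants: 16 (4aS,5R,8aR)-5-(Ar-methyl)-5,8a-dimethyl-2-(propan-2-ylidene)octahydronaphthalene-1,6-dione
Product: 17 (4aS,5R,8aR)-5-(Ar-methyl)-6-(methoxymethylidene)-5,8a-dimethyl-2-(propan-2-ylidene)octahydronaphthalen-1(2H)-one (E/Z mixture)
Conditions: MeOCH2PPh3Cl, KN(SiMe3)2, THF, 0 °C to 50 °C
Reagents that add atoms: (methoxymethyl)triphenylphosphonium chloride, COC[P+](c1ccccc1)(c1ccccc1)c1ccccc1.[Cl-]
Why: Wittig methoxymethylenation should take place at the saturated C6 ketone only, because the cross-conjugated C1 ketone lies between a quaternary carbon and a tetrasubstituted alkene.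

Step 11
Reactants: 17 (4aS,5R,8aR)-5-(Ar-methyl)-6-(methoxymethylidene)-5,8a-dimethyl-2-(propan-2-ylidene)octahydronaphthalen-1(2H)-one
Product: 18 (1R,4aS,5R,8aR)-5-(Ar-methyl)-6-(methoxymethylidene)-5,8a-dimethyl-2-(propan-2-ylidene)decahydronaphthalen-1-ol
Conditions: i-Bu2AlH, CH2Cl2, −78 °C
Reagents that add atoms: none
Why: 1,2-Reduction of the hindered enone should give the allylic alcohol (hydride from the face of the angular methyl); its configuration is lost again in step 13.

Step 12
Reactants: 18 (1R,4aS,5R,8aR)-5-(Ar-methyl)-6-(methoxymethylidene)-5,8a-dimethyl-2-(propan-2-ylidene)decahydronaphthalen-1-ol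
Product: 19 the C1 allylic chloride of 18, 1-chloro-5-(Ar-methyl)-6-(methoxymethylidene)-5,8a-dimethyl-2-(propan-2-ylidene)decahydronaphthalene (C4a, C5, C8a as in 18; C1 undefined; may hold the tertiary allylic isomer)
Conditions: MsCl, Et3N, LiCl, CH2Cl2/DMF, 0 °C
Reagents that add atoms: lithium chloride, [Li+].[Cl-]
Why: Mesylation and chloride displacement under basic conditions should give the allylic chloride without touching the acid-labile enol ether; both allylic isomers converge in the next step.

Step 13
Reactants: 19 the C1 allylic chloride of 18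
Product: 21 ethyl 3-[5-(Ar-methyl)-6-formyl-5,8a-dimethyl-2-(propan-2-ylidene)decahydronaphthalen-1-yl]propanoate (C1, C4a, C5, C8a as in 22; formyl equatorial after equilibration), via enol ether ester 20 (not isolated)
Conditions: BrZnCH2CH2CO2Et, NiCl2(MeOCH2CH2OMe) (10 mol%), 2,6-bis(4,4-dimethyl-2-oxazolin-2-yl)pyridine (13 mol%), NaCl, DMA, −10 °C; then 1 M HCl, THF, 0 °C
Reagents that add atoms: (3-ethoxy-3-oxopropyl)zinc bromide, CCOC(=O)CC[Zn]Br; water, O
Why: Nickel-catalysed Negishi allylic alkylation; the allylnickel intermediate should couple at the secondary C1 terminus (the CMe2 terminus would give a quaternary carbon), leaving the isopropylidene, and on the face cis to the C8a methyl because the axial C8 methylene shields the other face. The acidic work-up then hydrolyses the enol ether to the aldehyde.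

Step 14
Reactants: 21 ethyl 3-[5-(Ar-methyl)-6-formyl-5,8a-dimethyl-2-(propan-2-ylidene)decahydronaphthalen-1-yl]propanoate
Product: 22 3-[(1S,4aS,5S,6R,8aR)-5-(2-hydroxy-5-methoxy-3-methylbenzyl)-5,6,8a-trimethyl-2-(propan-2-ylidene)decahydronaphthalen-1-yl]propanoic acid (CNP0299684.4)
Conditions: N2H4·H2O, KOH, diethylene glycol, 130 °C then 200 °C; aqueous HCl work-up
Reagents that add atoms: potassium hydroxide, [K+].[OH-]
Why: Wolff–Kishner reduction (Huang-Minlon) should turn the formyl group into the C6 methyl after base equilibration of the aldehyde/hydrazone to the equatorial epimer (cis to the C5 methyl, favoured because the alternative chair places the substituent 1,3-diaxial to C4), while the hydroxide also saponifies the ester and cleaves the aryl silyl ether.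

**Compound list**

1 | 4-methoxy-2-methylphenol | COc1ccc(O)c(C)c1 | starting material
2 | 2,3-dibromoprop-1-ene | BrCC(Br)=C | starting material
3 | 1-[(2-bromoprop-2-en-1-yl)oxy]-4-methoxy-2-methylbenzene | COc1ccc(OCC(Br)=C)c(C)c1 | intermediate
4 | 2-(2-bromoprop-2-en-1-yl)-4-methoxy-6-methylphenol | COc1cc(C)c(O)c(CC(Br)=C)c1 | intermediate
5 | [2-(2-bromoprop-2-en-1-yl)-4-methoxy-6-methylphenoxy]tri(propan-2-yl)silane | COc1cc(C)c(O[Si](C(C)C)(C(C)C)C(C)C)c(CC(Br)=C)c1 | intermediate
6 | 5-chloropent-1-yne | ClCCCC#C | starting material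
7 | 3-methylcyclopent-2-en-1-one | CC1=CC(=O)CC1 | starting material
8 | (5-chloropent-1-en-2-yl)bis(2-methylpropyl)alane | CC(C)C[Al](CC(C)C)C(=C)CCCCl | intermediate
9 | (3R)-3-(5-chloropent-1-en-2-yl)-3-methylcyclopentan-1-one | C=C(CCCCl)[C@]1(C)CCC(=O)C1 | intermediate
10 | (3aR,7aR)-3a-methyl-4-methylideneoctahydro-1H-inden-1-one | O=C1[C@@H]2CCCC(=C)[C@]2(C)CC1 | intermediate
11 | (3aR,7aR)-3a-methylhexahydro-1H-indene-1,4(2H)-dione | O=C1[C@@H]2CCCC(=O)[C@]2(C)CC1 | intermediate
12 | {3-[5-methoxy-3-methyl-2-(triisopropylsilyloxy)phenyl]prop-1-en-2-yl}lithium | [Li]C(=C)Cc1cc(OC)cc(C)c1O[Si](C(C)C)(C(C)C)C(C)C | intermediate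
13 | (1S,3aR,7aR)-1-(3-Ar-prop-1-en-2-yl)-1-hydroxy-3a-methyloctahydro-4H-inden-4-one | O[C@]1(C(=C)Cc2cc(OC)cc(C)c2O[Si](C(C)C)(C(C)C)C(C)C)[C@@H]2CCCC(=O)[C@]2(C)CC1 | intermediate
14 | (1S,3aR,7aR)-1-(3-Ar-prop-1-en-2-yl)-1-hydroxy-5-(2-hydroxypropan-2-yl)-3a-methyloctahydro-4H-inden-4-one (C5 epimers) | O[C@]1(C(=C)Cc2cc(OC)cc(C)c2O[Si](C(C)C)(C(C)C)C(C)C)[C@@H]2CCC(C(C)(C)O)C(=O)[C@]2(C)CC1 | intermediate
15 | (4aS,5R,8aR)-5-(Ar-methyl)-2-(2-hydroxypropan-2-yl)-5,8a-dimethyloctahydronaphthalene-1,6-dione (C2 epimers) | COc1cc(C)c(O[Si](C(C)C)(C(C)C)C(C)C)c(C[C@]2(C)[C@@H]3CCC(C(C)(C)O)C(=O)[C@]3(C)CCC2=O)c1 | intermediate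
16 | (4aS,5R,8aR)-5-(Ar-methyl)-5,8a-dimethyl-2-(propan-2-ylidene)octahydronaphthalene-1,6-dione | COc1cc(C)c(O[Si](C(C)C)(C(C)C)C(C)C)c(C[C@]2(C)[C@@H]3CCC(=C(C)C)C(=O)[C@]3(C)CCC2=O)c1 | intermediate
17 | 6-(methoxymethylidene) enol ether of 16 (E/Z mixture) | COc1cc(C)c(O[Si](C(C)C)(C(C)C)C(C)C)c(C[C@]2(C)[C@@H]3CCC(=C(C)C)C(=O)[C@]3(C)CCC2=COC)c1 | intermediate
18 | (1R)-allylic alcohol from 17 | COc1cc(C)c(O[Si](C(C)C)(C(C)C)C(C)C)c(C[C@]2(C)[C@@H]3CCC(=C(C)C)[C@H](O)[C@]3(C)CCC2=COC)c1 | intermediate
19 | C1 allylic chloride from 18 (C1 undefined) | COc1cc(C)c(O[Si](C(C)C)(C(C)C)C(C)C)c(C[C@]2(C)[C@@H]3CCC(=C(C)C)C(Cl)[C@]3(C)CCC2=COC)c1 | intermediate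
20 | ethyl 3-[5-(Ar-methyl)-6-(methoxymethylidene)-5,8a-dimethyl-2-(propan-2-ylidene)decahydronaphthalen-1-yl]propanoate (stereocentres as in 22) | COc1cc(C)c(O[Si](C(C)C)(C(C)C)C(C)C)c(C[C@]2(C)[C@@H]3CCC(=C(C)C)[C@@H](CCC(=O)OCC)[C@]3(C)CCC2=COC)c1 | intermediate
21 | ethyl 3-[5-(Ar-methyl)-6-formyl-5,8a-dimethyl-2-(propan-2-ylidene)decahydronaphthalen-1-yl]propanoate (stereocentres as in 22) | COc1cc(C)c(O[Si](C(C)C)(C(C)C)C(C)C)c(C[C@]2(C)[C@@H]3CCC(=C(C)C)[C@@H](CCC(=O)OCC)[C@]3(C)CC[C@H]2C=O)c1 | intermediate
22 | 3-[(1S,4aS,5S,6R,8aR)-5-(2-hydroxy-5-methoxy-3-methylbenzyl)-5,6,8a-trimethyl-2-(propan-2-ylidene)decahydronaphthalen-1-yl]propanoic acid | COc1cc(C)c(O)c(C[C@]2(C)[C@@H]3CCC(=C(C)C)[C@@H](CCC(=O)O)[C@]3(C)CC[C@H]2C)c1 | target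

**Step count.** Total: 14 steps. Longest linear sequence: 11 steps (steps 4 to 14, from 6 and 7); the aryl fragment 5 takes 3 steps and joins in step 7.

**Steps most likely to fail**

Step 9. The cation equivalent at C5 may be captured by the carbinol oxygen (spiro-epoxide) or by the aryl ether oxygen with loss of silicon (dihydrobenzofuran), the C7 methylene may migrate in place of C4a, or facial control at C5 may be low. The fallback sets out from 14 and replaces the radical–polar crossover by an ionic, anti-selective seleniranium-triggered ring expansion followed by a separate reduction. PhSeCl in CH2Cl2 at −78 °C should give the ring-expanded (phenylselanyl)methyl diketone F1, and n-Bu3SnH in large excess with AIBN in toluene at 80 °C should cut the carbon–selenium bond to the methyl group. The route is rejoined at hydroxy diketone 15, which TsOH dehydrates to 16 as in step 9.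

Step 13. The zinc homoenolate may undergo β-hydride elimination, coupling may occur at the CMe2 terminus, the allyl unit may eliminate to a diene, or the two faces of C1 may not be distinguished. The fallback sets out from 19 and builds the C1–chain bond by a sigmatropic route whose regiochemistry is fixed. Indium metal, NaI and acrolein in DMF should give, by γ-selective Barbier allylation, the 1,5-dien-3-ol F2. KH and 18-crown-6 in THF should trigger the anionic oxy-Cope rearrangement, which forms the C1–CH2 bond on the less hindered face, sets the isopropylidene, and gives the aldehyde F3. AgNO3/NaOH in aqueous EtOH should oxidise it to the acid F4, and 1 M HCl in THF should hydrolyse the enol ether to the formyl acid F5. The conditions of step 14 then lead to 22, where the route is rejoined.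

Step 7. The organocerium reagent may also attack the six-ring ketone, may enolise the cyclopentanone, or may approach from the concave face. The fallback sets out from 10 and differentiates the two carbonyl groups by order of events. Ketalisation with (Me3SiOCH2)2 and catalytic Me3SiOTf at −78 °C should give the dioxolane F6, and ozonolysis with Me2S work-up the ketal ketone F7. LiN(i-Pr)2 then acetone should give the aldol F8, and SOCl2/pyridine followed by DBU the ketal enone F9. Aqueous HCl in acetone should release the diketone F10, in which only the cyclopentanone is open to attack. The alkenylcerium reagent made from 12 should then give the carbinol F11, and the cobalt conditions of step 9 (without the TsOH stage) return the route at 16.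

Further compounds
F1 | step 9 | (4aR,5S,8aR)-5-(Ar-methyl)-2-(2-hydroxypropan-2-yl)-8a-methyl-5-[(phenylselanyl)methyl]octahydronaphthalene-1,6-dione | COc1cc(C)c(O[Si](C(C)C)(C(C)C)C(C)C)c(C[C@]2(C[Se]c4ccccc4)[C@@H]3CCC(C(C)(C)O)C(=O)[C@]3(C)CCC2=O)c1
F2 | step 13 | 1,5-dien-3-ol: 4-[ring-A cyclohexenyl]-4-methylpent-1-en-3-ol, C1=C2 alkene in ring A, enol ether at C6 | COc1cc(C)c(O[Si](C(C)C)(C(C)C)C(C)C)c(C[C@]2(C)[C@@H]3CCC(C(C)(C)C(O)C=C)=C[C@]3(C)CCC2=COC)c1
F3 | step 13 | 3-[5-(Ar-methyl)-6-(methoxymethylidene)-5,8a-dimethyl-2-(propan-2-ylidene)decahydronaphthalen-1-yl]propanal | COc1cc(C)c(O[Si](C(C)C)(C(C)C)C(C)C)c(C[C@]2(C)[C@@H]3CCC(=C(C)C)[C@@H](CCC=O)[C@]3(C)CCC2=COC)c1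
F4 | step 13 | 3-[5-(Ar-methyl)-6-(methoxymethylidene)-5,8a-dimethyl-2-(propan-2-ylidene)decahydronaphthalen-1-yl]propanoic acid | COc1cc(C)c(O[Si](C(C)C)(C(C)C)C(C)C)c(C[C@]2(C)[C@@H]3CCC(=C(C)C)[C@@H](CCC(=O)O)[C@]3(C)CCC2=COC)c1
F5 | step 13 | 3-[5-(Ar-methyl)-6-formyl-5,8a-dimethyl-2-(propan-2-ylidene)decahydronaphthalen-1-yl]propanoic acid | COc1cc(C)c(O[Si](C(C)C)(C(C)C)C(C)C)c(C[C@]2(C)[C@@H]3CCC(=C(C)C)[C@@H](CCC(=O)O)[C@]3(C)CC[C@H]2C=O)c1
F6 | step 7 | ethylene ketal of 10 at the cyclopentanone | O1CCOC12[C@@H]3CCCC(=C)[C@]3(C)CC2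
F7 | step 7 | ethylene ketal of 11 at the cyclopentanone | O1CCOC12[C@@H]3CCCC(=O)[C@]3(C)CC2
F8 | step 7 | acetone aldol of F7 (epimers at the new CH) | O1CCOC12[C@@H]3CCC(C(C)(C)O)C(=O)[C@]3(C)CC2
F9 | step 7 | isopropylidene enone ketal | O1CCOC12[C@@H]3CCC(=C(C)C)C(=O)[C@]3(C)CC2
F10 | step 7 | (3aR,7aR)-3a-methyl-5-(propan-2-ylidene)hexahydro-1H-indene-1,4(2H)-dione | O=C1[C@@H]2CCC(=C(C)C)C(=O)[C@]2(C)CC1
F11 | step 7 | (1S,3aR,7aR)-1-(3-Ar-prop-1-en-2-yl)-1-hydroxy-3a-methyl-5-(propan-2-ylidene)octahydro-4H-inden-4-one | O[C@]1(C(=C)Cc2cc(OC)cc(C)c2O[Si](C(C)C)(C(C)C)C(C)C)[C@@H]2CCC(=C(C)C)C(=O)[C@]2(C)CC1
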